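**Strategy.** Everything rests on cutting the nine-membered carbocycle at C2–C3, its only unfunctionalised ethylene, which links cyclobutane carbon C1 to the oxygen-bearing quaternary carbon C4 of the chroman ring. With sulfur inserted between these two methylenes, the ring is first closed as a ten-membered thiacycle by C–S alkylation. Ramberg–Bäcklund contraction of the derived sulfone then deletes SO2 and creates the C2=C3 bond and the nine-membered ring in one operation. The precursor is a ten-membered cyclic sulfone that already carries the 4-phenylchroman stereotriad (C4, C5, C1'), the trans-cyclobutane (C1, C9), a C8 dioxolane and benzyl-protected phenols.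

Key step: step 22

Remark: atoms are numbered as in caryophyllane (C1/C9 cyclobutane ring fusion, C2–C3, C4 O-bearing quaternary carbon, C5, C6–C7, C8, C10, C11 gem-dimethyl, C1' benzylic CH); the given enantiomer has a (1S,9R) cyclobutane, antipodal to (−)-β-caryophyllene, so this ring is built de novo; locants in compound names are chroman or cyclobutane locants.

**Chroman fragment**

Step 1
Reactants: 1 2',4',6'-trihydroxyacetophenone
Product: 2 1-[2,4-bis(benzyloxy)-6-hydroxyphenyl]ethan-1-one
Conditions: BnBr (2.1 equiv), K2CO3, DMF, rt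
Reagents that add atoms: benzyl bromide, BrCc1ccccc1
Why: Williamson etherification alkylates the two free phenols, while the hydroxyl that is hydrogen-bonded to the acetyl group stays untouched with two equivalents of halide.

Step 2
Reactants: 2 1-[2,4-bis(benzyloxy)-6-hydroxyphenyl]ethan-1-one; 3 diethyl oxalate
Product: 5 ethyl 5,7-bis(benzyloxy)-4-oxo-4H-chromene-2-carboxylate, via diketo ester 4 (not isolated)
Conditions: NaOEt, EtOH, 0 °C to reflux; then HCl, EtOH, 60 °C
Reagents that add atoms: none
Why: Crossed Claisen condensation of the methyl ketone with the non-enolisable oxalate and acid-catalysed cyclodehydration of the diketo ester is the standard chromone-2-carboxylate synthesis.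

Step 3
Reactants: 5 ethyl 5,7-bis(benzyloxy)-4-oxo-4H-chromene-2-carboxylate
Product: 7 racemic ethyl 5,7-bis(benzyloxy)-2-methyl-4-oxochroman-2-carboxylate, via silyl enol ether 6 (not isolated)
Conditions: Me2CuLi (from MeLi and CuI), Me3SiCl, THF, −78 °C; aq. NH4Cl
Reagents that add atoms: lithium dimethylcuprate, C[Cu-]C.[Li+]
Why: Cuprate conjugate addition to the γ-oxo enoate occurs at the carbon β to the ketone, with Me3SiCl trapping the enolate, which creates the O-bearing quaternary carbon (C4 of the target) as a racemate.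

Step 4
Reactants: 7 racemic ethyl 5,7-bis(benzyloxy)-2-methyl-4-oxochroman-2-carboxylate
Product: 9 (R)-5,7-bis(benzyloxy)-2-methyl-4-oxochroman-2-carboxylic acid, via racemic acid 8 (not isolated)
Conditions: LiOH, THF/H2O, 0 °C; HCl; 1-phenylethylamine (enantiomer chosen for the R acid), EtOAc/EtOH, recrystallisation; 1 M HCl
Reagents that add atoms: lithium hydroxide, [Li+].[OH-]
Why: Saponification followed by classical resolution through fractional crystallisation of the diastereomeric ammonium salts should give the R acid, the amine enantiomer that makes the salt of this acid the less soluble one being found by trial.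

Step 5
Reactants: 9 (R)-5,7-bis(benzyloxy)-2-methyl-4-oxochroman-2-carboxylic acid
Product: 10 (R)-5,7-bis(benzyloxy)-2-(hydroxymethyl)-2-methylchroman-4-one
Conditions: BH3·THF, THF, 0 °C; MeOH
Reagents that add atoms: none
Why: Borane reduces the carboxylic acid far faster than the strongly deactivated trioxygenated aryl ketone, and the non-basic medium avoids the enolate that could racemise C2 by retro-oxa-Michael ring opening.

Step 6
Reactants: 10 (R)-5,7-bis(benzyloxy)-2-(hydroxymethyl)-2-methylchroman-4-one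
Product: 11 (R)-5,7-bis(benzyloxy)-2-methyl-4-[(triisopropylsilyl)oxy]-2-{[(triisopropylsilyl)oxy]methyl}-2H-chromene
Conditions: iPr3SiOTf (2.3 equiv), Et3N, CH2Cl2, 0 °C, exclusion of light
Reagents that add atoms: triisopropylsilyl triflate, CC(C)[Si](OS(=O)(=O)C(F)(F)F)(C(C)C)C(C)C
Why: Silyl triflate with amine silylates the alcohol and forms the silyl enol ether by soft enolisation without a free enolate, and light is excluded because 2H-chromenes can racemise by photochemical electrocyclic ring opening.

**Cyclobutane fragment**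

Step 7
Reactants: 12 (S)-4-[(tert-butyldimethylsilyl)oxy]cyclopent-2-en-1-one; 13 isobutene
Product: 14 (1R,4S,5R)-4-[(tert-butyldimethylsilyl)oxy]-6,6-dimethylbicyclo[3.2.0]heptan-2-one
Conditions: hν (λ > 300 nm, Pyrex), excess isobutene, CH2Cl2, −78 °C
Reagents that add atoms: none
Why: Enone–alkene [2+2] photocycloaddition should proceed head-to-tail (CMe2 on the enone β-carbon) and anti to the silyloxy group, which sets both cis ring-fusion carbons, with minor regio- and facial isomers removed by chromatography.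

Step 8
Reactants: 14 (1R,4S,5R)-4-[(tert-butyldimethylsilyl)oxy]-6,6-dimethylbicyclo[3.2.0]heptan-2-one
Product: 15 (1R,5R)-6,6-dimethylbicyclo[3.2.0]hept-3-en-2-one
Conditions: DBU, CH2Cl2, 0 °C
Reagents that add atoms: none
Why: E1cB β-elimination of silanolate from the β-silyloxy ketone gives the enone and removes the controlling stereocentre after it has relayed its chirality to the cyclobutane.

Step 9
Reactants: 15 (1R,5R)-6,6-dimethylbicyclo[3.2.0]hept-3-en-2-one
Product: 16 (1R,2R)-2-formyl-3,3-dimethylcyclobutane-1-carboxylic acid (cis; present largely as its cyclic hydroxy lactone)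
Conditions: OsO4 (2 mol%), NaIO4 (excess), 2,6-lutidine, dioxane/H2O, rt
Reagents that add atoms: sodium periodate, [Na+].[O-]I(=O)(=O)=O; water, O
Why: Lemieux–Johnson cleavage (dihydroxylation, then periodate cleavage of the diol and of the α-oxo aldehyde) excises the enone α-carbon as formic acid and leaves a carboxyl next to the ring CH2 and a formyl next to CMe2.

Step 10
Reactants: 16 (1R,2R)-2-formyl-3,3-dimethylcyclobutane-1-carboxylic acid
Product: 18 (1R,2S)-2-(hydroxymethyl)-3,3-dimethylcyclobutane-1-carboxylic acid, via trans formyl acid 17 (not isolated)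
Conditions: 1 M NaOH, H2O/THF, rt; then NaBH4, 0 °C; HCl to pH 2; NaHCO3 extraction
Reagents that add atoms: none
Why: In aqueous base only the aldehyde α-carbon can enolise, so thermodynamic epimerisation gives the trans formyl carboxylate before borohydride reduction, and residual cis material lactonises on acidification and is removed as a neutral compound.

Step 11
Reactants: 18 (1R,2S)-2-(hydroxymethyl)-3,3-dimethylcyclobutane-1-carboxylic acid
Product: 19 (1R,2S)-2-(hydroxymethyl)-N-methoxy-N,3,3-trimethylcyclobutane-1-carboxamide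
Conditions: MeNHOMe·HCl, EDC·HCl, HOBt (cat.), N-methylmorpholine, CH2Cl2, 0 °C to rt
Reagents that add atoms: N,O-dimethylhydroxylamine hydrochloride, CNOC.Cl
Why: Carbodiimide amide coupling gives the Weinreb amide, the amine outcompeting the hindered alcohol and the trans geometry preventing lactonisation.

Step 12
Reactants: 19 (1R,2S)-2-(hydroxymethyl)-N-methoxy-N,3,3-trimethylcyclobutane-1-carboxamide
Product: 20 (1R,2S)-2-(chloromethyl)-N-methoxy-N,3,3-trimethylcyclobutane-1-carboxamide
Conditions: PPh3, N-chlorosuccinimide, CH2Cl2, 0 °C to rt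
Reagents that add atoms: N-chlorosuccinimide, O=C1CCC(=O)N1Cl
Why: Appel-type chlorination by SN2 at the CH2 group leaves both stereocentres untouched and installs, early and in robust form, the leaving group that later closes the thiacycle.

Step 13
Reactants: 20 (1R,2S)-2-(chloromethyl)-N-methoxy-N,3,3-trimethylcyclobutane-1-carboxamide
Product: 21 1-[(1R,2S)-2-(chloromethyl)-3,3-dimethylcyclobutyl]prop-2-en-1-one
Conditions: CH2=CHMgBr, THF, −78 to 0 °C; inverse quench into cold 1 M HCl
Reagents that add atoms: vinylmagnesium bromide, C=C[Mg]Br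
Why: Grignard addition to the Weinreb amide stops at the chelated tetrahedral intermediate, and the inverse acidic quench releases the vinyl ketone without aza-Michael addition of the liberated hydroxylamine.

**Union and elaboration**

Step 14
Reactants: 11 (R)-5,7-bis(benzyloxy)-2-methyl-4-[(triisopropylsilyl)oxy]-2-{[(triisopropylsilyl)oxy]methyl}-2H-chromene; 21 1-[(1R,2S)-2-(chloromethyl)-3,3-dimethylcyclobutyl]prop-2-en-1-one
Product: 22 (2R)-5,7-bis(benzyloxy)-3-{3-[(1R,2S)-2-(chloromethyl)-3,3-dimethylcyclobutyl]-3-oxopropyl}-2-methyl-2-{[(triisopropylsilyl)oxy]methyl}chroman-4-one (mixture at C3)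
Conditions: TiCl4, CH2Cl2, −78 °C; aq. NaHCO3
Reagents that add atoms: none
Why: Mukaiyama–Michael addition forms the C5–C6 bond under non-basic conditions, so that no enolate able to expel the aryloxide arises, and the new stereocentre needs no control because it is erased in step 16.

Step 15
Reactants: 22 the 1,5-diketone of step 14
Product: 23 mono-ketal of 22 (side-chain ketone C8 as 1,3-dioxolane, chroman-4-one free)
Conditions: Me3SiOCH2CH2OSiMe3, Me3SiOTf (cat.), CH2Cl2, −78 to −20 °C; pyridine
Reagents that add atoms: 1,2-bis(trimethylsilyloxy)ethane, C[Si](C)(C)OCCO[Si](C)(C)C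
Why: Noyori ketalisation at low temperature selects the dialkyl ketone, because the chromanone carbonyl is a hindered, doubly vinylogous carbonate, and it spares the silyl ether.

Step 16
Reactants: 23 mono-ketal of 22
Product: 25 (2R)-5,7-bis(benzyloxy)-3-(2-{2-[(1R,2S)-2-(chloromethyl)-3,3-dimethylcyclobutyl]-1,3-dioxolan-2-yl}ethyl)-2-methyl-4-phenyl-2-{[(triisopropylsilyl)oxy]methyl}-2H-chromene, via carbinol 24 (not isolated)
Conditions: PhLi, CeCl3, THF, −78 °C; aq. NH4Cl; then PPTS (cat.), 4 Å sieves, CH2Cl2, rt, exclusion of light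
Reagents that add atoms: phenyllithium, [Li]c1ccccc1
Why: The organocerium reagent should add to the hindered, enolisable ketone without enolising it, and mild acid then ionises the tertiary diarylcarbinol, which can only lose the C3 proton (E1 dehydration) to give the tetrasubstituted C5=C1' alkene.

Step 17
Reactants: 25 the 4-phenyl-2H-chromene silyl ether of step 16
Product: 26 [(2R)-5,7-bis(benzyloxy)-3-(2-{2-[(1R,2S)-2-(chloromethyl)-3,3-dimethylcyclobutyl]-1,3-dioxolan-2-yl}ethyl)-2-methyl-4-phenyl-2H-chromen-2-yl]methanol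
Conditions: Bu4NF, THF, 0 °C to rt
Reagents that add atoms: none
Why: Fluoride desilylation frees the homoallylic alcohol under non-acidic conditions, so that the acid-sensitive diaryl alkene is not protonated and trapped by the hydroxyl.

Step 18
Reactants: 26 the homoallylic alcohol of step 17
Product: 27 [(2R,3R,4R)-5,7-bis(benzyloxy)-3-(2-{2-[(1R,2S)-2-(chloromethyl)-3,3-dimethylcyclobutyl]-1,3-dioxolan-2-yl}ethyl)-2-methyl-4-phenylchroman-2-yl]methanol
Conditions: [Ir(cod)(PCy3)(py)]PF6 (10 mol%), H2 (1 to 50 bar), CH2Cl2, rt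
Reagents that add atoms: none
Why: In this hydroxyl-directed homogeneous hydrogenation the iridium binds the CH2OH group and delivers both hydrogens to the alkene face syn to it, which sets C5–H and C1'–H cis to each other and to the CH2OH on C4, as the target requires.

Step 19
Reactants: 27 the chroman-2-ylmethanol of step 18
Product: 29 S-{[(2R,3R,4R)-5,7-bis(benzyloxy)-3-(2-{2-[(1R,2S)-2-(chloromethyl)-3,3-dimethylcyclobutyl]-1,3-dioxolan-2-yl}ethyl)-2-methyl-4-phenylchroman-2-yl]methyl} ethanethioate, via triflate 28 (not isolated)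
Conditions: Tf2O, 2,6-lutidine, CH2Cl2, −78 to 0 °C; then CH3COSK, DMF, 0 °C to rt
Reagents that add atoms: potassium thioacetate, CC(=O)[S-].[K+]
Why: The neopentyl-type alcohol is activated as triflate and displaced by thioacetate (SN2, no β-hydrogen for elimination) at a temperature at which the β-branched primary chloride should not react.

Step 20
Reactants: 29 the thioacetate of step 19
Product: 30 ten-membered cyclic sulfide (S between C2 and C3; C8 dioxolane; 5,7-bis(benzyloxy)-4-phenylchroman; trans-cyclobutane)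
Conditions: K2CO3, NaI (cat.), degassed MeOH/DMF, 50 °C, slow addition (high dilution)
Reagents that add atoms: none
Why: Methanolysis of the thioacetate frees the thiolate, which closes the ten-membered ring by intramolecular SN2 at the unhindered CH2Cl (10-exo-tet), helped by the long C–S bonds and by the two ring fusions that hold the chain ends close.

Step 21
Reactants: 30 the ten-membered cyclic sulfide
Product: 31 ten-membered cyclic sulfone (S,S-dioxide of 30)
Conditions: mCPBA (2.2 equiv), NaHCO3, CH2Cl2, 0 °C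
Reagents that add atoms: 3-chloroperbenzoic acid, OOC(=O)c1cccc(Cl)c1
Why: Peracid oxidation of the sulfide to the sulfone is much faster than attack on the arene, and the bicarbonate buffer protects the ketal.

Step 22
Reactants: 31 the ten-membered cyclic sulfone
Product: 34 nine-membered (Z)-C2=C3 cycloalkene (C8 dioxolane, bis(benzyl) ether), via bromo sulfone 32 (not isolated), via episulfone 33 (not isolated)
Conditions: KOH/Al2O3, BrCl2C–CCl2Br, t-BuOH/THF, 0 °C to rt
Reagents that add atoms: none
Why: KOH on alumina deprotonates an α-methylene of 31, the carbanion takes bromine from the perhaloethane to give 32 (drawn brominated at C2; bromination at C3 converges on the same episulfone), the carbanion on the other α-carbon displaces bromide to give 33, and cheletropic loss of SO2 forms the C2=C3 bond. The closest known reaction type is the Ramberg–Bäcklund ring contraction of medium and large cyclic sulfones with in situ halogenation. The nine-membered ring is closed by a 3-exo-tet 1,3-displacement inside the ten-membered ring followed by extrusion, so no medium-ring C–C closure from an open chain is needed. No stereocentre is created, the position of the alkene is dictated by the position of sulfur, and the Z alkene expected for this ring size is hydrogenated in the next step, so its geometry does not matter. The selectivity needed is that bromine transfer and 1,3-displacement outrun E1cB loss of the C4 aryloxide from the C3 carbanion, which is why bromine (fast transfer, fast displacement) is used at 0 °C on a solid base that keeps the carbanion concentration low. The dioxolane keeps C8 from enolising and being halogenated, the benzyl ethers are inert to the base, and the flanking carbons C1 and C4 cannot be deprotonated.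

**Endgame**

Step 23
Reactants: 34 the nine-membered cycloalkene
Product: 36 C8 ketone with saturated nine-membered ring and free 5,7-dihydroxychroman, via ketal diphenol 35 (not isolated)
Conditions: H2 (1 atm), Pd/C, THF/MeOH, rt; filter; then 1 M HCl, THF, rt
Reagents that add atoms: water, O
Why: Heterogeneous hydrogenation saturates the cycloalkene and hydrogenolyses both benzyl ethers in one operation, and dilute acid then hydrolyses the dioxolane, the trans ring fusion at C9 being the thermodynamically preferred one should the ketone enolise.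

Step 24
Reactants: 36 the C8 ketone
Product: 37 bis-deformyl psidial A (C8 exocyclic methylene, 5,7-dihydroxychroman)
Conditions: Ph3PCH3Br (excess), KOtBu, THF/toluene, 0 to 60 °C
Reagents that add atoms: methyltriphenylphosphonium bromide, C[P+](c1ccccc1)(c1ccccc1)c1ccccc1.[Br-]
Why: Wittig methylenation with excess ylide (two equivalents are held by the phenols as phenoxides) converts the hindered nine-ring ketone next to the cyclobutane into the exocyclic methylene.

Step 25
Reactants: 37 bis-deformyl psidial A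
Product: 39 psidial A, via bis-iminium salt 38 (not isolated)
Conditions: POCl3, DMF, MeCN, 0 °C to rt; then aq. NaOAc, 40 °C
Reagents that add atoms: N,N-dimethylformamide, CN(C)C=O; water, O
Why: Vilsmeier–Haack formylation attacks the free phloroglucinol-type ring at both open positions well below the temperature at which a 1,1-disubstituted alkene reacts, and acetate-buffered hydrolysis of the bis-iminium salt releases the dialdehyde without strong acid.

**Compound list**

1 | 2',4',6'-trihydroxyacetophenone | CC(=O)c1c(O)cc(O)cc1O | starting material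
2 | 1-[2,4-bis(benzyloxy)-6-hydroxyphenyl]ethan-1-one | CC(=O)c1c(O)cc(OCc2ccccc2)cc1OCc1ccccc1 | intermediate
3 | diethyl oxalate | CCOC(=O)C(=O)OCC | starting material
4 | ethyl 4-[2,4-bis(benzyloxy)-6-hydroxyphenyl]-2,4-dioxobutanoate | CCOC(=O)C(=O)CC(=O)c1c(O)cc(OCc2ccccc2)cc1OCc1ccccc1 | intermediate (not isolated)
5 | ethyl 5,7-bis(benzyloxy)-4-oxo-4H-chromene-2-carboxylate | CCOC(=O)c1cc(=O)c2c(OCc3ccccc3)cc(OCc3ccccc3)cc2o1 | intermediate
6 | racemic ethyl 5,7-bis(benzyloxy)-2-methyl-4-(trimethylsilyloxy)-2H-chromene-2-carboxylate | CCOC(=O)C1(C)C=C(O[Si](C)(C)C)c2c(OCc3ccccc3)cc(OCc3ccccc3)cc2O1 | intermediate (not isolated)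
7 | racemic ethyl 5,7-bis(benzyloxy)-2-methyl-4-oxochroman-2-carboxylate | CCOC(=O)C1(C)CC(=O)c2c(OCc3ccccc3)cc(OCc3ccccc3)cc2O1 | intermediate
8 | racemic 5,7-bis(benzyloxy)-2-methyl-4-oxochroman-2-carboxylic acid | OC(=O)C1(C)CC(=O)c2c(OCc3ccccc3)cc(OCc3ccccc3)cc2O1 | intermediate (not isolated)
9 | (R)-5,7-bis(benzyloxy)-2-methyl-4-oxochroman-2-carboxylic acid | OC(=O)[C@@]1(C)CC(=O)c2c(OCc3ccccc3)cc(OCc3ccccc3)cc2O1 | intermediate
10 | (R)-5,7-bis(benzyloxy)-2-(hydroxymethyl)-2-methylchroman-4-one | OC[C@@]1(C)CC(=O)c2c(OCc3ccccc3)cc(OCc3ccccc3)cc2O1 | intermediate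
11 | (R)-5,7-bis(benzyloxy)-2-methyl-4-[(triisopropylsilyl)oxy]-2-{[(triisopropylsilyl)oxy]methyl}-2H-chromene | CC(C)[Si](C(C)C)(C(C)C)OC[C@@]1(C)C=C(O[Si](C(C)C)(C(C)C)C(C)C)c2c(OCc3ccccc3)cc(OCc3ccccc3)cc2O1 | intermediate
12 | (S)-4-[(tert-butyldimethylsilyl)oxy]cyclopent-2-en-1-one | O=C1C[C@H](O[Si](C)(C)C(C)(C)C)C=C1 | starting material
13 | isobutene | C=C(C)C | starting material
14 | (1R,4S,5R)-4-[(tert-butyldimethylsilyl)oxy]-6,6-dimethylbicyclo[3.2.0]heptan-2-one | O=C1C[C@H](O[Si](C)(C)C(C)(C)C)[C@@H]2[C@H]1CC2(C)C | intermediate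
15 | (1R,5R)-6,6-dimethylbicyclo[3.2.0]hept-3-en-2-one | O=C1C=C[C@@H]2[C@H]1CC2(C)C | intermediate
16 | (1R,2R)-2-formyl-3,3-dimethylcyclobutane-1-carboxylic acid (cis, open form of the hydroxy lactone) | OC(=O)[C@@H]1CC(C)(C)[C@@H]1C=O | intermediate
17 | (1R,2S)-2-formyl-3,3-dimethylcyclobutane-1-carboxylic acid (trans) | OC(=O)[C@@H]1CC(C)(C)[C@H]1C=O | intermediate (not isolated)
18 | (1R,2S)-2-(hydroxymethyl)-3,3-dimethylcyclobutane-1-carboxylic acid | OC(=O)[C@@H]1CC(C)(C)[C@H]1CO | intermediate
19 | (1R,2S)-2-(hydroxymethyl)-N-methoxy-N,3,3-trimethylcyclobutane-1-carboxamide | CON(C)C(=O)[C@@H]1CC(C)(C)[C@H]1CO | intermediate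
20 | (1R,2S)-2-(chloromethyl)-N-methoxy-N,3,3-trimethylcyclobutane-1-carboxamide | CON(C)C(=O)[C@@H]1CC(C)(C)[C@H]1CCl | intermediate
21 | 1-[(1R,2S)-2-(chloromethyl)-3,3-dimethylcyclobutyl]prop-2-en-1-one | C=CC(=O)[C@@H]1CC(C)(C)[C@H]1CCl | intermediate
22 | (2R)-5,7-bis(benzyloxy)-3-{3-[(1R,2S)-2-(chloromethyl)-3,3-dimethylcyclobutyl]-3-oxopropyl}-2-methyl-2-{[(triisopropylsilyl)oxy]methyl}chroman-4-one (mixture at C3) | CC(C)[Si](C(C)C)(C(C)C)OC[C@@]1(C)C(CCC(=O)[C@@H]4CC(C)(C)[C@H]4CCl)C(=O)c2c(OCc3ccccc3)cc(OCc3ccccc3)cc2O1 | intermediate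
23 | mono-ketal of 22 (C8 as 1,3-dioxolane; mixture at C3) | CC(C)[Si](C(C)C)(C(C)C)OC[C@@]1(C)C(CCC4(OCCO4)[C@@H]5CC(C)(C)[C@H]5CCl)C(=O)c2c(OCc3ccccc3)cc(OCc3ccccc3)cc2O1 | intermediate
24 | 4-phenylchroman-4-ol from 23 (mixture at C3 and C4) | CC(C)[Si](C(C)C)(C(C)C)OC[C@@]1(C)C(CCC4(OCCO4)[C@@H]5CC(C)(C)[C@H]5CCl)C(O)(c6ccccc6)c2c(OCc3ccccc3)cc(OCc3ccccc3)cc2O1 | intermediate (not isolated)
25 | (2R)-5,7-bis(benzyloxy)-3-(2-{2-[(1R,2S)-2-(chloromethyl)-3,3-dimethylcyclobutyl]-1,3-dioxolan-2-yl}ethyl)-2-methyl-4-phenyl-2-{[(triisopropylsilyl)oxy]methyl}-2H-chromene | CC(C)[Si](C(C)C)(C(C)C)OC[C@@]1(C)C(CCC4(OCCO4)[C@@H]5CC(C)(C)[C@H]5CCl)=C(c6ccccc6)c2c(OCc3ccccc3)cc(OCc3ccccc3)cc2O1 | intermediate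
26 | [(2R)-5,7-bis(benzyloxy)-3-(2-{2-[(1R,2S)-2-(chloromethyl)-3,3-dimethylcyclobutyl]-1,3-dioxolan-2-yl}ethyl)-2-methyl-4-phenyl-2H-chromen-2-yl]methanol | OC[C@@]1(C)C(CCC4(OCCO4)[C@@H]5CC(C)(C)[C@H]5CCl)=C(c6ccccc6)c2c(OCc3ccccc3)cc(OCc3ccccc3)cc2O1 | intermediate
27 | [(2R,3R,4R)-5,7-bis(benzyloxy)-3-(2-{2-[(1R,2S)-2-(chloromethyl)-3,3-dimethylcyclobutyl]-1,3-dioxolan-2-yl}ethyl)-2-methyl-4-phenylchroman-2-yl]methanol | OC[C@@]1(C)[C@H](CCC4(OCCO4)[C@@H]5CC(C)(C)[C@H]5CCl)[C@H](c6ccccc6)c2c(OCc3ccccc3)cc(OCc3ccccc3)cc2O1 | intermediate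
28 | trifluoromethanesulfonate of 27 | FC(F)(F)S(=O)(=O)OC[C@@]1(C)[C@H](CCC4(OCCO4)[C@@H]5CC(C)(C)[C@H]5CCl)[C@H](c6ccccc6)c2c(OCc3ccccc3)cc(OCc3ccccc3)cc2O1 | intermediate (not isolated)
29 | S-{[(2R,3R,4R)-5,7-bis(benzyloxy)-3-(2-{2-[(1R,2S)-2-(chloromethyl)-3,3-dimethylcyclobutyl]-1,3-dioxolan-2-yl}ethyl)-2-methyl-4-phenylchroman-2-yl]methyl} ethanethioate | CC(=O)SC[C@@]1(C)[C@H](CCC4(OCCO4)[C@@H]5CC(C)(C)[C@H]5CCl)[C@H](c6ccccc6)c2c(OCc3ccccc3)cc(OCc3ccccc3)cc2O1 | intermediate
30 | ten-membered cyclic sulfide (S between C2 and C3, C8 dioxolane, bis(benzyl) ether; configuration as in the target) | C1COC2(O1)CC[C@@H]3[C@H](c4ccccc4)c4c(OCc5ccccc5)cc(OCc5ccccc5)cc4O[C@@]3(C)CSC[C@H]3[C@H]2CC3(C)C | intermediate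
31 | ten-membered cyclic sulfone (S,S-dioxide of 30) | C1COC2(O1)CC[C@@H]3[C@H](c4ccccc4)c4c(OCc5ccccc5)cc(OCc5ccccc5)cc4O[C@@]3(C)CS(=O)(=O)C[C@H]3[C@H]2CC3(C)C | intermediate
32 | C2-bromo derivative of sulfone 31 (mixture at C2) | C1COC2(O1)CC[C@@H]3[C@H](c4ccccc4)c4c(OCc5ccccc5)cc(OCc5ccccc5)cc4O[C@@]3(C)CS(=O)(=O)C(Br)[C@H]3[C@H]2CC3(C)C | intermediate (not isolated)
33 | C2–C3 episulfone (thiirane 1,1-dioxide fused to the nine-membered ring; ring carbons cis, not otherwise defined) | C1COC2(O1)CC[C@@H]3[C@H](c4ccccc4)c4c(OCc5ccccc5)cc(OCc5ccccc5)cc4O[C@@]3(C)C6C(S6(=O)=O)[C@H]3[C@H]2CC3(C)C | intermediate (not isolated)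
34 | nine-membered (Z)-C2=C3 cycloalkene, C8 dioxolane, bis(benzyl) ether | C1COC2(O1)CC[C@@H]3[C@H](c4ccccc4)c4c(OCc5ccccc5)cc(OCc5ccccc5)cc4O[C@@]3(C)/C=C\[C@H]3[C@H]2CC3(C)C | intermediate
35 | saturated nine-membered ring, C8 dioxolane, free 5,7-diphenol | C1COC2(O1)CC[C@@H]3[C@H](c4ccccc4)c4c(O)cc(O)cc4O[C@@]3(C)CC[C@H]3[C@H]2CC3(C)C | intermediate (not isolated)
36 | C8 ketone (bis-deformyl 8-nor-8-oxo psidial A) | O=C1CC[C@@H]2[C@H](c3ccccc3)c3c(O)cc(O)cc3O[C@@]2(C)CC[C@H]2[C@H]1CC2(C)C | intermediate
37 | bis-deformyl psidial A | C=C1CC[C@@H]2[C@H](c3ccccc3)c3c(O)cc(O)cc3O[C@@]2(C)CC[C@H]2[C@H]1CC2(C)C | intermediate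
38 | bis(N,N-dimethyliminium) dichloride at chroman C6 and C8 | C=C1CC[C@@H]2[C@H](c3ccccc3)c3c(O)c(C=[N+](C)C)c(O)c(C=[N+](C)C)c3O[C@@]2(C)CC[C@H]2[C@H]1CC2(C)C.[Cl-].[Cl-] | intermediate (not isolated)
39 | psidial A | C=C1CC[C@@H]2[C@H](c3ccccc3)c3c(O)c(C=O)c(O)c(C=O)c3O[C@@]2(C)CC[C@H]2[C@H]1CC2(C)C | target

**Step count.** Total: 25 steps. Longest linear sequence: 19 steps (steps 7–13, then 14–25); the chroman branch (steps 1–6, then 14–25) is 18.

**Steps most likely to fail**

Step 22. The C3 carbanion may expel the C4 aryloxide (E1cB opening of the chroman ring) before it is brominated or closes the episulfone, and over-bromination is a second drain. The fallback sets out from chloro alcohol 27 and avoids any carbanion next to C4. Dess–Martin oxidation should give the chloro aldehyde F1. Kornblum oxidation (NaI, NaHCO3, DMSO, 100 °C) should then give the dialdehyde F2. Intramolecular McMurry coupling (TiCl3(DME)1.5, Zn–Cu, DME, reflux, slow addition) should form C2=C3 reductively as the Z cycloalkene expected for a nine-membered ring, which is compound 34, where the route is rejoined.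

Step 18. Hydrogen uptake at the crowded tetrasubstituted diaryl alkene may be too slow, and traces of acid from the catalyst may make the hydroxyl add to the protonated alkene. The fallback sets out from carbinol 24, obtained by stopping step 16 before the acid treatment. Ionic hydrogenation (Et3SiH, CF3CO2H, CH2Cl2, −78 °C) replaces the hydroxyl by hydride through the diaryl cation and should give the silyl ether F3. Stereocontrol then rests on the substrate: Michael addition anti to the bulky silyloxymethyl group in step 14 for C5, and hydride delivery anti to the C5 side chain for C1'. This control is weaker than in the main route, so diastereomers may have to be separated. Bu4NF then gives 27.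

Step 20. Intermolecular alkylation (oligomers) and oxidative dimerisation of the thiol may outrun the ten-membered ring closure. The fallback sets out from thioacetate 29. CH3COSK with NaI (DMF, 60 °C) converts the chloride into the bis-thioacetate F4. Methanolysis and I2 oxidation at high dilution should close the eleven-membered cyclic disulfide F5, since S–S bond formation is reversible and corrects oligomers. Sulfur extrusion with P(NEt2)3 (benzene, 80 °C), in which the C3 thiolate displaces the phosphonium-activated sulfur at the unhindered C2, contracts it to cyclic sulfide 30.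

**Further compounds**

F1 | step 22 | (2R,3R,4R)-5,7-bis(benzyloxy)-3-(2-{2-[(1R,2S)-2-(chloromethyl)-3,3-dimethylcyclobutyl]-1,3-dioxolan-2-yl}ethyl)-2-methyl-4-phenylchroman-2-carbaldehyde | O=C[C@@]1(C)[C@H](CCC4(OCCO4)[C@@H]5CC(C)(C)[C@H]5CCl)[C@H](c6ccccc6)c2c(OCc3ccccc3)cc(OCc3ccccc3)cc2O1
F2 | step 22 | dialdehyde (chroman-2-carbaldehyde and cyclobutanecarbaldehyde; CH2Cl of F1 oxidised to CHO) | O=C[C@@]1(C)[C@H](CCC4(OCCO4)[C@@H]5CC(C)(C)[C@H]5C=O)[C@H](c6ccccc6)c2c(OCc3ccccc3)cc(OCc3ccccc3)cc2O1
F3 | step 18 | triisopropylsilyl ether of 27 | CC(C)[Si](C(C)C)(C(C)C)OC[C@@]1(C)[C@H](CCC4(OCCO4)[C@@H]5CC(C)(C)[C@H]5CCl)[C@H](c6ccccc6)c2c(OCc3ccccc3)cc(OCc3ccccc3)cc2O1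
F4 | step 20 | bis-thioacetate (CH2Cl of 29 replaced by CH2SC(O)CH3) | CC(=O)SC[C@@]1(C)[C@H](CCC4(OCCO4)[C@@H]5CC(C)(C)[C@H]5CSC(C)=O)[C@H](c6ccccc6)c2c(OCc3ccccc3)cc(OCc3ccccc3)cc2O1
F5 | step 20 | eleven-membered cyclic disulfide (S–S between C2 and C3) | C1COC2(O1)CC[C@@H]3[C@H](c4ccccc4)c4c(OCc5ccccc5)cc(OCc5ccccc5)cc4O[C@@]3(C)CSSC[C@H]3[C@H]2CC3(C)C
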